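Numbering used throughout: O1–O2–C3(CH2CO2H)–C4(CH3)–C5H2–C6(CH3)(C7H2–C8H(CH3)–nine methylenes C9 to C17–phenyl); the target is the 3S,4S,6R,8R acid.
Retrosynthetic cuts, in order: C3–CH2CO2H (cyclic peroxycarbenium ion plus silyl ketene acetal), C5–H (from a C5 iodide), O1–C6 together with C5–I (the only ring, from an open-chain hydroperoxy acetal), C4–C5 (alkenyl metal plus epoxy alcohol) and C11–C12 (Grignard reagent plus tosylate).
Enabling feature: C6 is a fully substituted peroxy carbon lying next to the unsubstituted C5H2 and 1,3 to the C4 methyl, so O1–C6 can be made by Markovnikov 6-endo attack of a C3 hydroperoxy acetal on an (E)-C5=C6 alkene, whose geometry rather than the size of its groups distinguishes the C6 methyl from C7.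
Forward order: the chain is joined at C11–C12, the C5≡C6 alkyne is turned into the E alkenyl iodide, C4–C5 is formed by epoxide opening, the diol is cut to the C3 aldehyde and converted into the hydroperoxy acetal, the 1,2-dioxane closes at O1–C6, iodine is removed, the acetate arm is added at C3 and the ester is hydrolysed.
Stereochemistry: C8 is bought with (R)-citronellol, C4 comes from the Sharpless epoxide of (E)-crotyl alcohol with one inversion, C6 is relayed from C4 through the E alkene in a chair transition state, and C3 is set by axial attack on the conformationally locked peroxycarbenium ion.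
Key step: step 13

Remark: the hydroperoxy acetal and the two 3-methoxy-1,2-dioxanes made from it are carried as mixtures of both C3 epimers (C3 is left undefined in their SMILES), because both epimers converge on one peroxycarbenium ion in step 15.

Step 1
Reactants: 1 (R)-citronellol, (3R)-3,7-dimethyloct-6-en-1-ol
Product: 2 tert-butyl{[(3R)-3,7-dimethyloct-6-en-1-yl]oxy}dimethylsilane (TBS ether of 1)
Conditions: TBSCl, imidazole, DMF, 0 °C to rt
Reagents that add atoms: tert-butyldimethylsilyl chloride, CC(C)(C)[Si](C)(C)Cl
Why: Imidazole-promoted silylation of the primary alcohol gives a TBS ether that should survive ozonolysis, borohydride, tosylation and the copper-catalysed Grignard coupling, while the C8 stereocentre bought with 1 is not touched.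

Step 2
Reactants: 2 tert-butyl{[(3R)-3,7-dimethyloct-6-en-1-yl]oxy}dimethylsilane
Product: 4 (4R)-6-(tert-butyldimethylsilyloxy)-4-methylhexan-1-ol, via silyloxy aldehyde 3 (not isolated)
Conditions: O3, CH2Cl2/MeOH, −78 °C; then NaBH4 (excess), −78 °C to rt
Reagents that add atoms: ozone, [O-][O+]=O
Why: Ozonolysis of the electron-rich trisubstituted alkene with reductive NaBH4 work-up cleaves off the isopropylidene end (as acetone, which the excess borohydride reduces on to propan-2-ol) and reduces the (4R)-6-(tert-butyldimethylsilyloxy)-4-methylhexanal 3 formed in the flask to the primary alcohol, the silyl ether being inert to both reagents.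

Step 3
Reactants: 4 (4R)-6-(tert-butyldimethylsilyloxy)-4-methylhexan-1-ol
Product: 5 (4R)-6-(tert-butyldimethylsilyloxy)-4-methylhexyl 4-methylbenzenesulfonate
Conditions: TsCl, Et3N, DMAP (cat.), CH2Cl2, 0 °C to rt
Reagents that add atoms: 4-toluenesulfonyl chloride, Cc1ccc(cc1)S(=O)(=O)Cl
Why: Sulfonylation of the unhindered primary alcohol should give the tosylate that serves as the sp3 electrophile of the chain coupling.

Step 4
Reactants: 5 (4R)-6-(tert-butyldimethylsilyloxy)-4-methylhexyl 4-methylbenzenesulfonate; 6 (6-bromohexyl)benzene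
Product: 8 tert-butyldimethyl{[(3R)-3-methyl-12-phenyldodecyl]oxy}silane, via 6-phenylhexylmagnesium bromide 7 (not isolated)
Conditions: 6, Mg, THF, rt to 40 °C; then 5, Li2CuCl4 (5 mol %), THF, −78 °C to rt
Reagents that add atoms: none
Why: In this Kochi-type (Fouquet–Schlosser) coupling the alkylcopper species generated from the Grignard reagent and Li2CuCl4 should displace the primary tosylate with clean C11–C12 bond formation, and neither the silyl ether nor the remote stereocentre takes part.

Step 5
Reactants: 8 tert-butyldimethyl{[(3R)-3-methyl-12-phenyldodecyl]oxy}silane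
Product: 9 (3R)-3-methyl-12-phenyldodecan-1-ol
Conditions: p-TsOH·H2O (cat.), MeOH, rt
Reagents that add atoms: none
Why: Acid-catalysed methanolysis cleaves the primary TBS ether, and the rest of the molecule (alkyl chain, phenyl ring, tertiary C–H stereocentre) is indifferent to dilute acid.

Step 6
Reactants: 9 (3R)-3-methyl-12-phenyldodecan-1-ol
Product: 10 (3R)-3-methyl-12-phenyldodecanal
Conditions: TEMPO (10 mol %), PhI(OAc)2, CH2Cl2, rt
Reagents that add atoms: none
Why: The TEMPO/PhI(OAc)2 oxidation (oxoammonium-mediated, Piancatelli–Margarita conditions) should stop at the aldehyde, whose stereocentre is β to the carbonyl group and therefore cannot epimerise.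

Step 7
Reactants: 10 (3R)-3-methyl-12-phenyldodecanal
Product: 11 (4R)-4-methyl-13-phenyltridec-1-yne
Conditions: dimethyl (1-diazo-2-oxopropyl)phosphonate, K2CO3, MeOH, 0 °C to rt
Reagents that add atoms: dimethyl (1-diazo-2-oxopropyl)phosphonate (Ohira–Bestmann reagent), CC(=O)C(=[N+]=[N-])P(=O)(OC)OC
Why: In the Ohira–Bestmann version of the Seyferth–Gilbert homologation, methanolysis of the reagent releases the diazomethylphosphonate anion, which adds to the aldehyde, eliminates dimethyl phosphate and loses dinitrogen with a 1,2-hydrogen shift to give the terminal alkyne, whose new carbon is C5.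

Step 8
Reactants: 11 (4R)-4-methyl-13-phenyltridec-1-yne
Product: 13 (1E,4R)-1-iodo-2,4-dimethyl-13-phenyltridec-1-ene, via alkenyl(dimethyl)alane 12 (not isolated)
Conditions: Me3Al (2 equiv), Cp2ZrCl2 (0.2 equiv), CH2Cl2, 0 °C to rt; then I2, THF, −30 to 0 °C
Reagents that add atoms: trimethylaluminium, C[Al](C)C; iodine, II
Why: Negishi zirconium-catalysed carboalumination adds CH3 and aluminium syn across the terminal alkyne with the metal on C5, and iodinolysis of the C–Al bond of dimethyl[(1E,4R)-2,4-dimethyl-13-phenyltridec-1-en-1-yl]alane 12 with retention should give the E iodide, which fixes the C5=C6 geometry, brings the C6 methyl and allows the minor regioisomer, the zirconium residues and the excess Me3Al to be removed.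

Step 9
Reactants: 14 (E)-but-2-en-1-ol (crotyl alcohol)
Product: 15 [(2S,3S)-3-methyloxiran-2-yl]methanol
Conditions: Ti(OiPr)4 (5 mol %), L-(+)-diethyl tartrate (6 mol %), t-BuOOH (anhydrous), 4 Å molecular sieves, CH2Cl2, −20 °C; non-aqueous work-up
Reagents that add atoms: tert-butyl hydroperoxide, CC(C)(C)OO
Why: In the Sharpless asymmetric epoxidation the Ti(OiPr)4/L-(+)-tartrate complex delivers the peroxide oxygen to the face of the E allylic alcohol that leads to the (2S,3S)-epoxide, so that the methyl-bearing carbon (the future C4) has the configuration that one inversion will turn into 4S.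

Step 10
Reactants: 13 (1E,4R)-1-iodo-2,4-dimethyl-13-phenyltridec-1-ene; 15 [(2S,3S)-3-methyloxiran-2-yl]methanol
Product: 19 (2R,3S,4E,7R)-3,5,7-trimethyl-16-phenylhexadec-4-ene-1,2-diol, via alkenyllithium 16 (not isolated), via diethyl(alkenyl)alane 17 (not isolated), via dimethylaluminium epoxy alkoxide 18 (not isolated)
Conditions: 13, t-BuLi (2 equiv), Et2O/hexane, −78 °C; Et2AlCl (1 equiv), −78 to 0 °C; then 15 (1.5 equiv) pre-treated with Me3Al (1.5 equiv) in CH2Cl2, −30 °C to rt; aq. potassium sodium tartrate
Reagents that add atoms: none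
Why: Iodine–lithium exchange with retention and transmetalation of alkenyllithium 16 with Et2AlCl give diethyl[(1E,4R)-2,4-dimethyl-13-phenyltridec-1-en-1-yl]alane 17 in known amount and free of the carboalumination residues, and this neutral alane should open the dimethylaluminium alkoxide 18 of the epoxy alcohol at the methyl-bearing carbon with inversion, as in the hydroxyl-directed C3-selective opening of 2,3-epoxy alcohols by organoaluminium reagents (the alkoxide-bound aluminium chelates and activates the epoxide oxygen while the external alane transfers its sp2 carbon in preference to ethyl), which sets C4 as S and leaves a 1,2-diol ready for cleavage.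

Step 11
Reactants: 19 (2R,3S,4E,7R)-3,5,7-trimethyl-16-phenylhexadec-4-ene-1,2-diol
Product: 20 (2S,3E,6R)-2,4,6-trimethyl-15-phenylpentadec-3-enal
Conditions: NaIO4 on silica gel, CH2Cl2, 0 °C; filtered and used at once
Reagents that add atoms: none
Why: Glycol cleavage (Malaprade reaction) with silica-supported NaIO4 unveils the C3 aldehyde under neutral conditions without aqueous work-up, so that the epimerisable C4 stereocentre and the β,γ-position of the alkene should survive if the filtered solution is taken straight into the next step.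

Step 12
Reactants: 20 (2S,3E,6R)-2,4,6-trimethyl-15-phenylpentadec-3-enal
Product: 21 (2S,3E,6R)-1-hydroperoxy-1-methoxy-2,4,6-trimethyl-15-phenylpentadec-3-ene (both C1 epimers; C1 is C3 in target numbering)
Conditions: H2O2 (anhydrous, in Et2O, 5 equiv), MeOH, PPTS (cat.), −20 to 0 °C
Reagents that add atoms: hydrogen peroxide, OO; methanol, CO
Why: Acid-catalysed peroxyacetalisation, in which the hemiacetal ionises to the methoxycarbenium ion and the α-effect nucleophile H2O2 captures it, should give the same 1-methoxyalkyl hydroperoxide that ozonolysis in methanol produces, the weak acid and low temperature sparing C4, and the configuration of the new acetal carbon is immaterial.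

Step 13
Reactants: 21 (2S,3E,6R)-1-hydroperoxy-1-methoxy-2,4,6-trimethyl-15-phenylpentadec-3-ene
Product: 22 (4R,5S,6R)-5-iodo-3-methoxy-4,6-dimethyl-6-[(2R)-2-methyl-11-phenylundecyl]-1,2-dioxane (both C3 epimers)
Conditions: NIS (1.2 equiv), CH2Cl2, −78 to −20 °C, dark
Reagents that add atoms: N-iodosuccinimide, C1CC(=O)N(I)C1=O
Why: NIS forms an iodonium ion reversibly on the C5=C6 alkene and the terminal hydroperoxide oxygen opens it at the tertiary carbon C6 from the face opposite to iodine, so that the O1–C6 and C5–I bonds arise in one anti addition; the closest known reaction type is the halonium- or mercury-induced cyclisation of unsaturated hydroperoxides and unsaturated hydroperoxy acetals to halo-1,2-dioxanes. The single ring formed, the 1,2-dioxane O1–O2–C3–C4–C5–C6, closes in the 6-endo-trig mode, because the 5-exo alternative would require attack at the secondary C5 against the positive charge that builds up at C6. The new quaternary stereocentre C6 is controlled by C4 and by the alkene geometry: in the chair transition state the substituent trans to C4 (C7) must lie equatorial and the cis one (the C6 methyl) axial, and the C4 methyl stays equatorial because the other chair would bring it syn-diaxial to the C6 methyl, the same contact that allylic 1,3-strain already penalises in the open chain, which gives 6R with the two ring methyls trans. The second new centre, C5 (S, iodine equatorial and anti to O1), follows from the anti addition and is erased in step 14, while C3 stays an epimer mixture. The step therefore needs 6-endo regioselectivity, secured by the tertiary alkene terminus, and attack on one alkene face, secured by the equatorial C4 methyl together with the geometrically pure E alkene made in step 8.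

Step 14
Reactants: 22 (4R,5S,6R)-5-iodo-3-methoxy-4,6-dimethyl-6-[(2R)-2-methyl-11-phenylundecyl]-1,2-dioxane
Product: 23 (4S,6R)-3-methoxy-4,6-dimethyl-6-[(2R)-2-methyl-11-phenylundecyl]-1,2-dioxane (both C3 epimers)
Conditions: Bu3SnH (5 equiv, 1 M), Et3B (0.2 equiv), air, toluene, −20 to 0 °C
Reagents that add atoms: none
Why: Radical chain deiodination, started by Et3B and air at low temperature, should replace iodine by hydrogen because the secondary C5 radical is trapped by concentrated Bu3SnH much faster than it can fragment the neighbouring C6–O1 bond or attack O1 to give an epoxide, and the O–O bond, C4 and C6 are not involved.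

Step 15
Reactants: 23 (4S,6R)-3-methoxy-4,6-dimethyl-6-[(2R)-2-methyl-11-phenylundecyl]-1,2-dioxane; 24 tert-butyl[(1-methoxyethenyl)oxy]dimethylsilane (1-(tert-butyldimethylsilyloxy)-1-methoxyethene)
Product: 25 methyl 2-{(3S,4S,6R)-4,6-dimethyl-6-[(2R)-2-methyl-11-phenylundecyl]-1,2-dioxan-3-yl}acetate
Conditions: TMSOTf (0.3 equiv), CH2Cl2, −78 °C
Reagents that add atoms: none
Why: In this Mukaiyama-type addition to a peroxy acetal, TMSOTf ionises the C3 methoxy group of either epimer to one cyclic peroxycarbenium ion whose half-chair is locked with C7 and the C4 methyl equatorial and the C6 methyl axial, and the silyl ketene acetal should add axially at C3, anti to the axial C4–H and on the face away from the axial C6 methyl, to give the 3,4-cis (3S) ester.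

Step 16
Reactants: 25 methyl 2-{(3S,4S,6R)-4,6-dimethyl-6-[(2R)-2-methyl-11-phenylundecyl]-1,2-dioxan-3-yl}acetate
Product: 26 2-{(3S,4S,6R)-4,6-dimethyl-6-[(2R)-2-methyl-11-phenylundecyl]-1,2-dioxan-3-yl}acetic acid (target, CNP0181677.1)
Conditions: LiOH, THF/H2O, 0 °C; then 1 M HCl to pH 3
Reagents that add atoms: lithium hydroxide, [Li+].[OH-]
Why: Saponification at 0 °C should succeed because hydroxide adds to the ester carbonyl faster than it can enolise the β-peroxy ester (ring-opening elimination) or remove the C3–H (Kornblum–DeLaMare fragmentation), the carboxylate formed is inert to both paths, and mild acidification frees the acid with all four stereocentres intact.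

Compound list
1 | (R)-citronellol, (3R)-3,7-dimethyloct-6-en-1-ol | C[C@H](CCC=C(C)C)CCO | starting material
2 | tert-butyl{[(3R)-3,7-dimethyloct-6-en-1-yl]oxy}dimethylsilane | C[C@H](CCC=C(C)C)CCO[Si](C)(C)C(C)(C)C | intermediate
3 | (4R)-6-(tert-butyldimethylsilyloxy)-4-methylhexanal (not isolated) | C[C@H](CCC=O)CCO[Si](C)(C)C(C)(C)C | intermediate
4 | (4R)-6-(tert-butyldimethylsilyloxy)-4-methylhexan-1-ol | C[C@H](CCCO)CCO[Si](C)(C)C(C)(C)C | intermediate
5 | (4R)-6-(tert-butyldimethylsilyloxy)-4-methylhexyl 4-methylbenzenesulfonate | C[C@H](CCCOS(=O)(=O)c1ccc(C)cc1)CCO[Si](C)(C)C(C)(C)C | intermediate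
6 | (6-bromohexyl)benzene | BrCCCCCCc1ccccc1 | starting material
7 | 6-phenylhexylmagnesium bromide (not isolated) | Br[Mg]CCCCCCc1ccccc1 | intermediate
8 | tert-butyldimethyl{[(3R)-3-methyl-12-phenyldodecyl]oxy}silane | C[C@H](CCCCCCCCCc1ccccc1)CCO[Si](C)(C)C(C)(C)C | intermediate
9 | (3R)-3-methyl-12-phenyldodecan-1-ol | C[C@H](CCCCCCCCCc1ccccc1)CCO | intermediate
10 | (3R)-3-methyl-12-phenyldodecanal | C[C@H](CCCCCCCCCc1ccccc1)CC=O | intermediate
11 | (4R)-4-methyl-13-phenyltridec-1-yne | C#CC[C@H](C)CCCCCCCCCc1ccccc1 | intermediate
12 | dimethyl[(1E,4R)-2,4-dimethyl-13-phenyltridec-1-en-1-yl]alane (not isolated) | C[Al](C)/C=C(\C)C[C@H](C)CCCCCCCCCc1ccccc1 | intermediate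
13 | (1E,4R)-1-iodo-2,4-dimethyl-13-phenyltridec-1-ene | I/C=C(\C)C[C@H](C)CCCCCCCCCc1ccccc1 | intermediate
14 | (E)-but-2-en-1-ol (crotyl alcohol) | C/C=C/CO | starting material
15 | [(2S,3S)-3-methyloxiran-2-yl]methanol | C[C@@H]1O[C@H]1CO | intermediate
16 | [(1E,4R)-2,4-dimethyl-13-phenyltridec-1-en-1-yl]lithium (not isolated) | [Li]/C=C(\C)C[C@H](C)CCCCCCCCCc1ccccc1 | intermediate
17 | diethyl[(1E,4R)-2,4-dimethyl-13-phenyltridec-1-en-1-yl]alane (not isolated) | CC[Al](CC)/C=C(\C)C[C@H](C)CCCCCCCCCc1ccccc1 | intermediate
18 | dimethylaluminium [(2S,3S)-3-methyloxiran-2-yl]methoxide (not isolated) | C[C@@H]1O[C@H]1CO[Al](C)C | intermediate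
19 | (2R,3S,4E,7R)-3,5,7-trimethyl-16-phenylhexadec-4-ene-1,2-diol | OC[C@H](O)[C@@H](C)/C=C(\C)C[C@H](C)CCCCCCCCCc1ccccc1 | intermediate
20 | (2S,3E,6R)-2,4,6-trimethyl-15-phenylpentadec-3-enal | O=C[C@@H](C)/C=C(\C)C[C@H](C)CCCCCCCCCc1ccccc1 | intermediate
21 | (2S,3E,6R)-1-hydroperoxy-1-methoxy-2,4,6-trimethyl-15-phenylpentadec-3-ene (both C1 epimers) | COC(OO)[C@@H](C)/C=C(\C)C[C@H](C)CCCCCCCCCc1ccccc1 | intermediate
22 | (4R,5S,6R)-5-iodo-3-methoxy-4,6-dimethyl-6-[(2R)-2-methyl-11-phenylundecyl]-1,2-dioxane (both C3 epimers) | C[C@H](CCCCCCCCCc1ccccc1)C[C@]1(C)[C@@H](I)[C@H](C)C(OC)OO1 | intermediate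
23 | (4S,6R)-3-methoxy-4,6-dimethyl-6-[(2R)-2-methyl-11-phenylundecyl]-1,2-dioxane (both C3 epimers) | C[C@H](CCCCCCCCCc1ccccc1)C[C@]1(C)C[C@H](C)C(OC)OO1 | intermediate
24 | tert-butyl[(1-methoxyethenyl)oxy]dimethylsilane | C=C(OC)O[Si](C)(C)C(C)(C)C | starting material
25 | methyl 2-{(3S,4S,6R)-4,6-dimethyl-6-[(2R)-2-methyl-11-phenylundecyl]-1,2-dioxan-3-yl}acetate | C[C@H](CCCCCCCCCc1ccccc1)C[C@]1(C)C[C@H](C)[C@H](CC(=O)OC)OO1 | intermediate
26 | 2-{(3S,4S,6R)-4,6-dimethyl-6-[(2R)-2-methyl-11-phenylundecyl]-1,2-dioxan-3-yl}acetic acid | C[C@H](CCCCCCCCCc1ccccc1)C[C@]1(C)C[C@H](C)[C@H](CC(=O)O)OO1 | target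

Total step count: 16.
Longest linear sequence: 15 steps (steps 1 to 8 and 10 to 16, from (R)-citronellol 1); the epoxide branch adds step 9.

Steps most likely to fail

Step 13 (key cyclisation). What may go wrong: oxidation of the hydroperoxide by the N-iodo reagent instead of alkene activation, competing 5-exo closure, or incomplete facial discrimination in a loose transition state, which would erode the configuration at C6. The fallback sets out from aldehyde 20 and comes back to the route at dioxane 23. The aldehyde would be converted with HC(OMe)3 and PPTS in methanol into the dimethyl acetal (2S,3E,6R)-1,1-dimethoxy-2,4,6-trimethyl-15-phenylpentadec-3-ene F1. Isayama–Mukaiyama hydroperoxysilylation (Co(acac)2, O2, Et3SiH) would then add hydrogen to C5 and the silylperoxy group to the tertiary C6, giving triethyl{[(2S,6R)-1,1-dimethoxy-2,4,6-trimethyl-15-phenylpentadecan-4-yl]peroxy}silane F2 as both C6 epimers. p-TsOH in methanol would remove the silyl group and close the ring by intramolecular peroxy-acetal exchange at C3, giving 23 together with its C6 epimer (4S,6S)-3-methoxy-4,6-dimethyl-6-[(2R)-2-methyl-11-phenylundecyl]-1,2-dioxane F3, to be separated by chromatography. This path gives up the stereochemical relay to C6, but it rests on established peroxide chemistry and also bypasses steps 12 and 14.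

Step 12 (hydroperoxy acetal). What may go wrong: acid-promoted enolisation of the aldehyde with epimerisation at C4, migration of the C5=C6 double bond into conjugation, or over-addition of H2O2 to the geminal bis-hydroperoxide. The fallback sets out from aldehyde 20 and comes back to the route at iodo-dioxane 22. The aldehyde would be treated with anhydrous ethereal H2O2 without any acid to give the perhydrate (2S,3E,6R)-1-hydroperoxy-2,4,6-trimethyl-15-phenylpentadec-3-en-1-ol F4. NIS would close it in the same 6-endo manner to the cyclic peroxy hemiacetal (4R,5S,6R)-5-iodo-4,6-dimethyl-6-[(2R)-2-methyl-11-phenylundecyl]-1,2-dioxan-3-ol F5. Only then, with the carbonyl carbon locked in the ring, would methanol and PPTS exchange the anomeric hydroxyl for methoxy through the cyclic peroxycarbenium ion to give 22.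

Step 10 (epoxide opening). What may go wrong: attack at the CH2OH-bearing epoxide carbon leading to the 1,3-diol, transfer of an ethyl or methyl group instead of the alkenyl group, opening of the activated epoxide by the LiI and LiCl present, or sluggish transfer from a single equivalent of alane. The fallback sets out from epoxy alcohol 15 (with iodide 13 as the partner) and comes back to the route at diol 19. The epoxy alcohol would be silylated (TBDPSCl, imidazole) to tert-butyl{[(2S,3S)-3-methyloxiran-2-yl]methoxy}diphenylsilane F6. Alkenyllithium 16, made from 13 as in step 10, would open F6 in the presence of BF3·OEt2 at −78 °C at the methyl-bearing carbon, distal to the bulky and electron-withdrawing silyloxymethyl group, with inversion, to give (2R,3S,4E,7R)-1-(tert-butyldiphenylsilyloxy)-3,5,7-trimethyl-16-phenylhexadec-4-en-2-ol F7. Bu4NF in THF would then remove the silyl group to give 19.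

Further compounds
F1 | step 13 | (2S,3E,6R)-1,1-dimethoxy-2,4,6-trimethyl-15-phenylpentadec-3-ene | COC(OC)[C@@H](C)/C=C(\C)C[C@H](C)CCCCCCCCCc1ccccc1
F2 | step 13 | triethyl{[(2S,6R)-1,1-dimethoxy-2,4,6-trimethyl-15-phenylpentadecan-4-yl]peroxy}silane (both C4 epimers) | COC(OC)[C@@H](C)CC(C)(OO[Si](CC)(CC)CC)C[C@H](C)CCCCCCCCCc1ccccc1
F3 | step 13 | (4S,6S)-3-methoxy-4,6-dimethyl-6-[(2R)-2-methyl-11-phenylundecyl]-1,2-dioxane (C6 epimer of 23, both C3 epimers) | C[C@H](CCCCCCCCCc1ccccc1)C[C@@]1(C)C[C@H](C)C(OC)OO1
F4 | step 12 | (2S,3E,6R)-1-hydroperoxy-2,4,6-trimethyl-15-phenylpentadec-3-en-1-ol (both C1 epimers) | OC(OO)[C@@H](C)/C=C(\C)C[C@H](C)CCCCCCCCCc1ccccc1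
F5 | step 12 | (4R,5S,6R)-5-iodo-4,6-dimethyl-6-[(2R)-2-methyl-11-phenylundecyl]-1,2-dioxan-3-ol (both C3 epimers) | C[C@H](CCCCCCCCCc1ccccc1)C[C@]1(C)[C@@H](I)[C@H](C)C(O)OO1
F6 | step 10 | tert-butyl{[(2S,3S)-3-methyloxiran-2-yl]methoxy}diphenylsilane | C[C@@H]1O[C@H]1CO[Si](c1ccccc1)(c1ccccc1)C(C)(C)C
F7 | step 10 | (2R,3S,4E,7R)-1-(tert-butyldiphenylsilyloxy)-3,5,7-trimethyl-16-phenylhexadec-4-en-2-ol | CC(C)(C)[Si](c1ccccc1)(c1ccccc1)OC[C@H](O)[C@@H](C)/C=C(\C)C[C@H](C)CCCCCCCCCc1ccccc1
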